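## Retrosynthetic overview
1. Endgame on the intact bicycle: C11–OOH comes from Co-catalysed hydrosilylperoxidation of a C11=C12 isopropenyl group. The 1β-OH comes from C1 allylic oxidation followed by α-face Luche reduction, and the angelate from Yamaguchi acylation of the 3β-OH.
2. The cross-conjugated dienone comes from a bicyclic 6,8-dione by Stork–Danheiser transposition, which removes a temporary C6 oxygen.
3. Key disconnection: C5–C10 and C7–C8 are formed together by a base-induced Michael–Dieckmann bicyclisation of the acyclic keto-ynoate 14. Ring A (C1–C5, C10) closes first and ring B (C5–C10) second, in the same flask.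
4. Enabling feature: in ring B, C8(=O)–C9–C10 is an acyl/β-carbon 1,3-dielectrophile (an ynoate). C5 and C7 lie 1,3 across C6, so a ketone placed at C6 makes both nucleophilic (ring B is a C5-blocked resorcinol with consonant polarities). Quaternary C5 blocks aromatisation, and the C1–C4 chain makes the first closure 6-exo.
5. Compound 14 is built linearly from 5-(trimethylsilyl)pent-4-ynal by catalytic enantioselective anti-tiglylboration (sets C3 and C4), hydroboration, isobutenyl addition and alkyne methoxycarbonylation.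

Key step: step 11

Remark: eremophilane numbering is used (C1 carbinol, C3 acyloxy, C4/C5 methyl-bearing, C6=C7, C8 ketone, C9=C10, C11 hydroperoxy carbon), and β is the face of the C4/C5 methyls. Epimers at the future C5 in 9–14 are inconsequential because C5 is planarised in step 11, and 16 is drawn as one enol tautomer of the 6,8-dione.

## Route

Step 1
Reactants: 1 5-(trimethylsilyl)pent-4-yn-1-ol
Product: 2 5-(trimethylsilyl)pent-4-ynal
Conditions: Dess–Martin periodinane, CH2Cl2, 0 °C to rt
Reagents that add atoms: none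
Why: Dess–Martin oxidation stops at the aldehyde under near-neutral conditions and leaves the C-silyl alkyne untouched.

Step 2
Reactants: 3 (E)-2-methylbut-2-en-1-ol (tiglyl alcohol)
Product: 4 (E)-2-methylbut-2-enylboronic acid pinacol ester
Conditions: B2pin2, Pd(MeCN)4(BF4)2 (5 mol %), DMSO–MeOH, 50 °C
Reagents that add atoms: bis(pinacolato)diboron CC1(C)OB(OC1(C)C)B1OC(C)(C)C(C)(C)O1
Why: Palladium-catalysed allylic borylation of the free allylic alcohol runs through an η3-allyl-palladium species that is borylated at its unsubstituted terminus, which should give the linear (E)-allylboronate.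

Step 3
Reactants: 2 5-(trimethylsilyl)pent-4-ynal; 4 (E)-2-methylbut-2-enylboronic acid pinacol ester
Product: 6 (3R,4S)-2,3-dimethyl-8-(trimethylsilyl)oct-1-en-7-yn-4-ol, via O-Bpin borate 5 (not isolated)
Conditions: (R)-TRIP (5 mol %), toluene, −30 °C; aq NaHCO3 work-up
Reagents that add atoms: none
Why: Chiral-phosphoric-acid-catalysed allylboration through a closed Zimmerman–Traxler chair, in which the (E)-γ-methyl group gives the anti relationship and (R)-TRIP directs attack to the Re face of the aldehyde, sets the future C3 (S) and C4 (R).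

Step 4
Reactants: 6 (3R,4S)-2,3-dimethyl-8-(trimethylsilyl)oct-1-en-7-yn-4-ol
Product: 7 (3R,4S)-4-(tert-butyldimethylsilyloxy)-2,3-dimethyl-8-(trimethylsilyl)oct-1-en-7-yne
Conditions: TBSOTf, 2,6-lutidine, CH2Cl2, 0 °C
Reagents that add atoms: tert-butyldimethylsilyl triflate CC(C)(C)[Si](C)(C)OS(=O)(=O)C(F)(F)F
Why: Silylation with the triflate covers the hindered secondary alcohol with a group that should survive borane, Grignard, alkoxide and hydride reagents.

Step 5
Reactants: 7 (3R,4S)-4-(tert-butyldimethylsilyloxy)-2,3-dimethyl-8-(trimethylsilyl)oct-1-en-7-yne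
Product: 9 (3R,4S)-4-(tert-butyldimethylsilyloxy)-2,3-dimethyl-8-(trimethylsilyl)oct-7-yn-1-ol (C2 epimers), via B-alkyl-9-BBN adduct 8 (not isolated)
Conditions: 9-BBN, THF, 0 °C to rt; then 30% H2O2, aq NaOAc
Reagents that add atoms: hydrogen peroxide OO; 9-borabicyclo[3.3.1]nonane [H]B1C2CCCC1CCC2 (boron and its carbons only in 8)
Why: Hydroboration–oxidation with 9-BBN is anti-Markovnikov and much faster on a 1,1-disubstituted alkene than on a silyl-capped internal alkyne, and the new C2 centre needs no control.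

Step 6
Reactants: 9 (3R,4S)-4-(tert-butyldimethylsilyloxy)-2,3-dimethyl-8-(trimethylsilyl)oct-7-yn-1-ol
Product: 10 (3R,4S)-4-(tert-butyldimethylsilyloxy)-2,3-dimethyl-8-(trimethylsilyl)oct-7-ynal (C2 epimers)
Conditions: Dess–Martin periodinane, CH2Cl2, rt
Reagents that add atoms: none
Why: Dess–Martin oxidation gives the α-branched aldehyde without touching either silyl group.

Step 7
Reactants: 10 (3R,4S)-4-(tert-butyldimethylsilyloxy)-2,3-dimethyl-8-(trimethylsilyl)oct-7-ynal
Product: 11 (6R,7S)-7-(tert-butyldimethylsilyloxy)-2,5,6-trimethyl-11-(trimethylsilyl)undec-2-en-10-yn-4-ol (C4 and C5 epimers)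
Conditions: Me2C=CHMgBr, THF, −78 to 0 °C; H2O quench
Reagents that add atoms: 2-methylprop-1-enylmagnesium bromide CC(C)=C[Mg]Br
Why: Grignard 1,2-addition brings in C7, C11 and both C11 methyls, and the carbinol configuration is erased in the next step.

Step 8
Reactants: 11 (6R,7S)-7-(tert-butyldimethylsilyloxy)-2,5,6-trimethyl-11-(trimethylsilyl)undec-2-en-10-yn-4-ol
Product: 12 (6R,7S)-7-(tert-butyldimethylsilyloxy)-2,5,6-trimethyl-11-(trimethylsilyl)undec-2-en-10-yn-4-one (C5 epimers)
Conditions: Dess–Martin periodinane, CH2Cl2, rt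
Reagents that add atoms: none
Why: Dess–Martin oxidation of the allylic alcohol gives the β,β-dimethyl enone that serves as the temporary C6 ketone.

Step 9
Reactants: 12 (6R,7S)-7-(tert-butyldimethylsilyloxy)-2,5,6-trimethyl-11-(trimethylsilyl)undec-2-en-10-yn-4-one
Product: 13 (6R,7S)-7-(tert-butyldimethylsilyloxy)-2,5,6-trimethylundec-2-en-10-yn-4-one (C5 epimers)
Conditions: K2CO3 (0.2 equiv), MeOH, rt
Reagents that add atoms: none
Why: Catalytic methanolysis cleaves the C(sp)–Si bond selectively, because the secondary TBS ether and the hindered enone are inert to this weak base.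

Step 10
Reactants: 13 (6R,7S)-7-(tert-butyldimethylsilyloxy)-2,5,6-trimethylundec-2-en-10-yn-4-one
Product: 14 methyl (6S,7R)-6-(tert-butyldimethylsilyloxy)-7,8,11-trimethyl-9-oxododec-10-en-2-ynoate (C8 epimers)
Conditions: PdCl2 (5 mol %), CuCl2 (2.2 equiv), NaOAc (2.2 equiv), CO (1 atm), MeOH, rt
Reagents that add atoms: carbon monoxide [C-]#[O+]; methanol CO
Why: Palladium(II)-catalysed oxidative methoxycarbonylation of the terminal alkyne installs the ynoate (C8) without a strong base, so the enolisable enone is tolerated.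

Step 11
Reactants: 14 methyl (6S,7R)-6-(tert-butyldimethylsilyloxy)-7,8,11-trimethyl-9-oxododec-10-en-2-ynoate
Product: 16 (3S,4R,5R)-3-(tert-butyldimethylsilyloxy)-8-hydroxyeremophila-7,9,11-trien-6-one (enol of the 6,8-dione), via Z-cyclohexylideneacetate 15 (not isolated)
Conditions: KOt-Bu (1.15 equiv), THF/t-BuOH 10:1, 0.01 M, −20 °C to rt; then 1 M HCl
Reagents that add atoms: none
Why: Reversible enolisation funnels 14 through its C5 (α′) enolate, the only enolate with a six-membered option, which adds 6-exo-dig to C10 of the ynoate (ring A, C5–C10 bond) and gives 15 after protonation of the allenolate at C9; γ-deprotonation of the 3-methylbut-2-enoyl group then gives the extended dienolate, whose α-carbon C7 attacks the ester carbonyl C8 in a 6-(enolexo)-exo-trig Dieckmann closure (ring B, C7–C8 bond) with loss of methoxide. The closest known reaction type is the consecutive Michael–Claisen [3+3] annulation of ketones with unsaturated esters to cyclohexane-1,3-diones, run here intramolecularly on an alkynoate. The only new stereocentre, C5, is controlled by C4: A(1,3) strain places C4–H in the enolate plane next to C6, the C4 methyl anti to the forming bond and the tether on the attacking face, which makes the C4 and C5 methyls cis (C5 methyl axial, C6 equatorial on ring A). The step needs C- over O-acylation, the Z geometry at C9=C10 and the correct use of the two ketone α-positions: the enol lactone, the E/Z isomers and the alkyne/allene isomers all interconvert under alkoxide through the C1-deprotonated dienolate, whereas only C-acylation ends in the stabilised 1,3-diketone enolate, which is the thermodynamic sink and also consumes the liberated methoxide. High dilution and t-BuOH as proton shuttle should suppress intermolecular Michael addition and a second Michael addition of C9 to C11.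

Step 12
Reactants: 16 (3S,4R,5R)-3-(tert-butyldimethylsilyloxy)-8-hydroxyeremophila-7,9,11-trien-6-one
Product: 17 (3S,4R,5R)-3-(tert-butyldimethylsilyloxy)-8-methoxyeremophila-7,9,11-trien-6-one
Conditions: Me2SO4, K2CO3, acetone, reflux
Reagents that add atoms: dimethyl sulfate COS(=O)(=O)OC
Why: O-alkylation of the vinylogous acid with a hard electrophile should favour the C8 oxygen, which is flanked only by C9–H, over the neopentyl C6 oxygen next to quaternary C5, and this gives the regioisomer needed for the transposition.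

Step 13
Reactants: 17 (3S,4R,5R)-3-(tert-butyldimethylsilyloxy)-8-methoxyeremophila-7,9,11-trien-6-one
Product: 20 (3S,4R,5R)-3-hydroxyeremophila-6,9,11-trien-8-one, via C6 carbinol 18 (not isolated), via TBS-protected trienone 19 (not isolated)
Conditions: LiAlH4, Et2O, 0 °C; H2O quench, filtration; then 48% aq HF, MeCN, 0 °C to rt
Reagents that add atoms: water O
Why: Stork–Danheiser transposition (1,2-hydride addition at C6, acid ionisation to the C8 oxocarbenium ion, hydrolysis) moves the carbonyl to C8, leaves C6=C7 and erases the temporary C6 oxygen, and the same aqueous HF cleaves the TBS ether.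

Step 14
Reactants: 20 (3S,4R,5R)-3-hydroxyeremophila-6,9,11-trien-8-one; 21 angelic acid, (Z)-2-methylbut-2-enoic acid
Product: 22 (3S,4R,5R)-3-angeloyloxyeremophila-6,9,11-trien-8-one
Conditions: 21, 2,4,6-Cl3C6H2COCl, Et3N, toluene, rt; then 20, 80 °C
Reagents that add atoms: none
Why: Yamaguchi mixed-anhydride esterification run without DMAP acylates the hindered axial 3β-alcohol and keeps the Z geometry, because no nucleophilic catalyst is present to add reversibly to the enoate.

Step 15
Reactants: 22 (3S,4R,5R)-3-angeloyloxyeremophila-6,9,11-trien-8-one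
Product: 23 (3S,4R,5R)-3-angeloyloxyeremophila-6,9,11-triene-1,8-dione
Conditions: Rh2(cap)4 (1 mol %), 70% aq t-BuOOH, ClCH2CH2Cl, 40 °C
Reagents that add atoms: tert-butyl hydroperoxide CC(C)(C)OO
Why: Dirhodium caprolactamate/TBHP allylic oxidation removes the C1–H that is γ to the dienone and gives a fully conjugated radical, as in the conversion of steroidal 4-en-3-ones into 4-ene-3,6-diones, and the base-free medium spares the β-acyloxy ketone.

Step 16
Reactants: 23 (3S,4R,5R)-3-angeloyloxyeremophila-6,9,11-triene-1,8-dione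
Product: 24 (1R,3S,4R,5R)-3-angeloyloxy-1-hydroxyeremophila-6,9,11-trien-8-one
Conditions: NaBH4, CeCl3·7H2O, MeOH, −78 °C
Reagents that add atoms: none
Why: In the Luche reduction the cross-conjugated, C7-substituted C8 carbonyl is the less electrophilic one, and the β-face of C1 is blocked by the syn-axial C5 methyl and C3 acyloxy groups, so hydride should arrive from the α-face and set the 1β (R) alcohol.

Step 17
Reactants: 24 (1R,3S,4R,5R)-3-angeloyloxy-1-hydroxyeremophila-6,9,11-trien-8-one
Product: 26 (1R,3S,4R,5R)-3-angeloyloxy-1-hydroxy-11-hydroperoxyeremophila-6,9-dien-8-one (CNP0300636.1), via triethylsilyl peroxide 25 (not isolated)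
Conditions: Co(thd)2 (10 mol %), Et3SiH (2 equiv), O2 (1 atm), ClCH2CH2Cl, rt; then cat. HCl, MeOH, 0 °C
Reagents that add atoms: dioxygen O=O; triethylsilane CC[SiH](CC)CC (silicon only in 25)
Why: In the Mukaiyama–Isayama hydrosilylperoxidation the cobalt hydride transfers H• to the unhindered C12 methylene, the delocalised radical takes up O2 at tertiary C11 rather than at the neopentyl C6 terminus so that C6=C7 stays conjugated, and methanolysis of the silyl peroxide frees the hydroperoxide.

## Compound list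
1 | 5-(trimethylsilyl)pent-4-yn-1-ol | C[Si](C)(C)C#CCCCO | starting material
2 | 5-(trimethylsilyl)pent-4-ynal | C[Si](C)(C)C#CCCC=O | intermediate
3 | (E)-2-methylbut-2-en-1-ol | C/C=C(\C)CO | starting material
4 | (E)-2-methylbut-2-enylboronic acid pinacol ester | C/C=C(\C)CB1OC(C)(C)C(C)(C)O1 | intermediate
5 | O-Bpin borate of 6 | CC1(C)OB(O[C@H]([C@H](C)C(C)=C)CCC#C[Si](C)(C)C)OC1(C)C | intermediate
6 | (3R,4S)-2,3-dimethyl-8-(trimethylsilyl)oct-1-en-7-yn-4-ol | O[C@H]([C@H](C)C(C)=C)CCC#C[Si](C)(C)C | intermediate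
7 | (3R,4S)-4-(tert-butyldimethylsilyloxy)-2,3-dimethyl-8-(trimethylsilyl)oct-1-en-7-yne | CC(C)(C)[Si](C)(C)O[C@H]([C@H](C)C(C)=C)CCC#C[Si](C)(C)C | intermediate
8 | B-alkyl-9-BBN adduct of 7 | CC(C)(C)[Si](C)(C)O[C@H]([C@H](C)C(C)CB1C2CCCC1CCC2)CCC#C[Si](C)(C)C | intermediate
9 | (3R,4S)-4-(tert-butyldimethylsilyloxy)-2,3-dimethyl-8-(trimethylsilyl)oct-7-yn-1-ol (C2 epimers) | CC(C)(C)[Si](C)(C)O[C@H]([C@H](C)C(C)CO)CCC#C[Si](C)(C)C | intermediate
10 | (3R,4S)-4-(tert-butyldimethylsilyloxy)-2,3-dimethyl-8-(trimethylsilyl)oct-7-ynal (C2 epimers) | CC(C)(C)[Si](C)(C)O[C@H]([C@H](C)C(C)C=O)CCC#C[Si](C)(C)C | intermediate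
11 | (6R,7S)-7-(tert-butyldimethylsilyloxy)-2,5,6-trimethyl-11-(trimethylsilyl)undec-2-en-10-yn-4-ol (C4, C5 epimers) | CC(C)(C)[Si](C)(C)O[C@H]([C@H](C)C(C)C(O)C=C(C)C)CCC#C[Si](C)(C)C | intermediate
12 | (6R,7S)-7-(tert-butyldimethylsilyloxy)-2,5,6-trimethyl-11-(trimethylsilyl)undec-2-en-10-yn-4-one (C5 epimers) | CC(C)(C)[Si](C)(C)O[C@H]([C@H](C)C(C)C(=O)C=C(C)C)CCC#C[Si](C)(C)C | intermediate
13 | (6R,7S)-7-(tert-butyldimethylsilyloxy)-2,5,6-trimethylundec-2-en-10-yn-4-one (C5 epimers) | CC(C)(C)[Si](C)(C)O[C@H]([C@H](C)C(C)C(=O)C=C(C)C)CCC#C | intermediate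
14 | methyl (6S,7R)-6-(tert-butyldimethylsilyloxy)-7,8,11-trimethyl-9-oxododec-10-en-2-ynoate (C8 epimers) | COC(=O)C#CCC[C@H](O[Si](C)(C)C(C)(C)C)[C@H](C)C(C)C(=O)C=C(C)C | intermediate
15 | methyl (Z)-2-[(2R,3R,4S)-4-(tert-butyldimethylsilyloxy)-2,3-dimethyl-2-(3-methylbut-2-enoyl)cyclohexylidene]acetate | COC(=O)/C=C1/CC[C@H](O[Si](C)(C)C(C)(C)C)[C@H](C)[C@@]1(C)C(=O)C=C(C)C | intermediate
16 | (3S,4R,5R)-3-(tert-butyldimethylsilyloxy)-8-hydroxyeremophila-7,9,11-trien-6-one | CC(C)(C)[Si](C)(C)O[C@H]1CCC2=CC(O)=C(C(C)=C)C(=O)[C@]2(C)[C@H]1C | intermediate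
17 | (3S,4R,5R)-3-(tert-butyldimethylsilyloxy)-8-methoxyeremophila-7,9,11-trien-6-one | CC(C)(C)[Si](C)(C)O[C@H]1CCC2=CC(OC)=C(C(C)=C)C(=O)[C@]2(C)[C@H]1C | intermediate
18 | (3S,4R,5R)-3-(tert-butyldimethylsilyloxy)-8-methoxyeremophila-7,9,11-trien-6-ol (C6 epimers) | CC(C)(C)[Si](C)(C)O[C@H]1CCC2=CC(OC)=C(C(C)=C)C(O)[C@]2(C)[C@H]1C | intermediate
19 | (3S,4R,5R)-3-(tert-butyldimethylsilyloxy)eremophila-6,9,11-trien-8-one | CC(C)(C)[Si](C)(C)O[C@H]1CCC2=CC(=O)C(C(C)=C)=C[C@]2(C)[C@H]1C | intermediate
20 | (3S,4R,5R)-3-hydroxyeremophila-6,9,11-trien-8-one | O[C@H]1CCC2=CC(=O)C(C(C)=C)=C[C@]2(C)[C@H]1C | intermediate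
21 | angelic acid, (Z)-2-methylbut-2-enoic acid | C/C=C(/C)C(=O)O | starting material
22 | (3S,4R,5R)-3-angeloyloxyeremophila-6,9,11-trien-8-one | C/C=C(/C)C(=O)O[C@H]1CCC2=CC(=O)C(C(C)=C)=C[C@]2(C)[C@H]1C | intermediate
23 | (3S,4R,5R)-3-angeloyloxyeremophila-6,9,11-triene-1,8-dione | C/C=C(/C)C(=O)O[C@H]1CC(=O)C2=CC(=O)C(C(C)=C)=C[C@]2(C)[C@H]1C | intermediate
24 | (1R,3S,4R,5R)-3-angeloyloxy-1-hydroxyeremophila-6,9,11-trien-8-one | C/C=C(/C)C(=O)O[C@H]1C[C@@H](O)C2=CC(=O)C(C(C)=C)=C[C@]2(C)[C@H]1C | intermediate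
25 | (1R,3S,4R,5R)-3-angeloyloxy-1-hydroxy-11-(triethylsilylperoxy)eremophila-6,9-dien-8-one | C/C=C(/C)C(=O)O[C@H]1C[C@@H](O)C2=CC(=O)C(C(C)(C)OO[Si](CC)(CC)CC)=C[C@]2(C)[C@H]1C | intermediate
26 | (1R,3S,4R,5R)-3-angeloyloxy-1-hydroxy-11-hydroperoxyeremophila-6,9-dien-8-one | C/C=C(/C)C(=O)O[C@H]1C[C@@H](O)C2=CC(=O)C(C(C)(C)OO)=C[C@]2(C)[C@H]1C | target

## Step count and risks
Total step count: 17. Longest linear sequence: 16 (steps 1 and 3–17).

Steps most likely to fail:

**Step 11.** The equilibrating alkoxide may consume the ynoate by conjugate addition or by isomerisation to an unreactive 2,4-dienoate before the hindered C5 enolate closes. The cascade may also stall after ring A. The fallback sets out from 14. Soft enolisation (TMSOTf, Et3N, CH2Cl2, 0 °C) gives the 2-silyloxydiene methyl (6S,7R)-6-(tert-butyldimethylsilyloxy)-7,8,11-trimethyl-9-(trimethylsilyloxy)dodeca-8,10-dien-2-ynoate F1. A TiCl4-promoted intramolecular Mukaiyama–Michael addition at −78 °C then closes ring A under Lewis-acid instead of base activation and gives 15, now isolated. A separate Dieckmann condensation (NaOMe, MeOH), which also equilibrates the C9=C10 geometry, closes ring B and comes back to the route at 16.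

**Step 17.** The delocalised C11/C6 allyl radical may be captured by O2 at C6. Hydrogen-atom transfer may also reach the angelate or the enone double bonds. The fallback sets out from 24. Conjugate reduction with Stryker's reagent at C6, the only enone β-carbon that carries hydrogen, gives (1R,3S,4R,5R)-3-angeloyloxy-1-hydroxyeremophila-9,11-dien-8-one F4. DBU then moves the isopropenyl double bond into conjugation and gives (1R,3S,4R,5R)-3-angeloyloxy-1-hydroxyeremophila-7(11),9-dien-8-one F5. A Schenck ene reaction (tetraphenylporphyrin, O2, hν, CH2Cl2, 0 °C) on this s-cis isopropylidene ketone, with the geminal selectivity typical of unsaturated carbonyl compounds (oxygen to C11, hydrogen from C6), comes back to the route at 26.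

**Step 15.** Hydrogen abstraction may occur at the isopropenyl or angelate methyl groups, peroxyl radicals may add to the diene, or angelic acid may be lost by β-elimination from the new 1-ketone. The fallback sets out from 22. TESOTf/Et3N gives the C1(10),C8 tetraenol silyl ether F2. A vinylogous Rubottom oxidation with dimethyldioxirane attacks its electron-rich C1 terminus and gives the C1-epimeric carbinols 3-angeloyloxy-1-hydroxyeremophila-6,9,11-trien-8-one F3. Dess–Martin oxidation of both epimers comes back to the route at 23, so the facial outcome of the oxygenation does not matter.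

## Further compounds
F1 | step 11 | methyl (6S,7R)-6-(tert-butyldimethylsilyloxy)-7,8,11-trimethyl-9-(trimethylsilyloxy)dodeca-8,10-dien-2-ynoate | COC(=O)C#CCC[C@H](O[Si](C)(C)C(C)(C)C)[C@H](C)C(C)=C(O[Si](C)(C)C)C=C(C)C
F2 | step 15 | (3S,4R,5R)-3-angeloyloxy-8-(triethylsilyloxy)eremophila-1(10),6,8,11-tetraene | C/C=C(/C)C(=O)O[C@H]1CC=C2C=C(O[Si](CC)(CC)CC)C(C(C)=C)=C[C@]2(C)[C@H]1C
F3 | step 15 | (3S,4R,5R)-3-angeloyloxy-1-hydroxyeremophila-6,9,11-trien-8-one (C1 epimers) | C/C=C(/C)C(=O)O[C@H]1CC(O)C2=CC(=O)C(C(C)=C)=C[C@]2(C)[C@H]1C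
F4 | step 17 | (1R,3S,4R,5R)-3-angeloyloxy-1-hydroxyeremophila-9,11-dien-8-one (C7 epimers) | C/C=C(/C)C(=O)O[C@H]1C[C@@H](O)C2=CC(=O)C(C(C)=C)C[C@]2(C)[C@H]1C
F5 | step 17 | (1R,3S,4R,5R)-3-angeloyloxy-1-hydroxyeremophila-7(11),9-dien-8-one | C/C=C(/C)C(=O)O[C@H]1C[C@@H](O)C2=CC(=O)C(=C(C)C)C[C@]2(C)[C@H]1C
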